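**Plan**

- Locants follow the carbon chain: C1 lactone carbonyl, C2 its α-carbon, C3 the enol carbon bearing OH, C4 (Me), C5, C6 (Me), C7 ketone, C8, C9, C10, C11 (OH), C12 (Me, ether O), C13 (Me, OH), C14, C15 (lactone O), C16 (ether O; bonded to C2, C8 and C15). The enabling feature is the 2-oxabicyclo[2.2.2]octane with bridgeheads C12 and C15 and bridges O–C16, C13–C14 and C11–C10, which is the retron of a 3-hydroxy-2-pyrone [4+2] adduct.
- Retrosynthetic cuts, in order: C8–C16 (transannular Michael), C8=C9 (ring-closing metathesis) and C7–C8, C2–C3 (tetronate acylation), C13–CH3, C2=C16 together with O–C1 (intramolecular Wittig on the lactone carbonyl), and last C10–C15 and C11–C12 ([4+2]).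
- Forward ring order: oxabicyclo[2.2.2]octene carbocycle (step 5), butenolide (step 6), 11-membered carbocycle (step 20), then cyclopentane and cyclooctane together (step 22).
- Stereochemistry: C12/C15 from the chiral amine catalyst; C10/C11 from the exo-ester mode and the E-alkene, with C–B oxidation proceeding with retention; C13 from methyl addition anti to the C11 silyl ether; C4/C6 from desymmetrisation of the meso anhydride; C16/C8 from the ring constraint of the transannular closure.

Key step: step 5

In each of the two cinchona-catalysed steps (5 and 14) the catalyst pseudoenantiomer, quinine- or quinidine-derived, is chosen to deliver the drawn enantiomer.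

**Route**

Step 1
Reactants: 1 galactaric acid
Product: 3 3-hydroxy-2-oxo-2H-pyran-6-carboxylic acid, via 3-acetoxy pyrone acid 2 (not isolated)
Conditions: Ac2O, NaOAc, 100 °C; then conc. aq. HCl, 60 °C
Reagents that add atoms: none
Why: Acetic anhydride effects the known triple dehydration–lactonisation of an aldaric acid to a 3-acyloxy-2-pyrone-6-carboxylic acid, and acid hydrolysis then cleaves the enol acetate, no stereocentre surviving.

Step 2
Reactants: 3 3-hydroxy-2-oxo-2H-pyran-6-carboxylic acid
Product: 4 3-hydroxy-6-(hydroxymethyl)-2H-pyran-2-one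
Conditions: BH3·SMe2 (3.5 equiv), THF, 0 °C → rt; MeOH quench
Reagents that add atoms: none
Why: Borane reduces a free carboxylic acid through its acyloxyborane much faster than a conjugated lactone (chemoselective borane reduction), so only the C6 carboxyl should be taken to the primary alcohol.

Step 3
Reactants: 4 3-hydroxy-6-(hydroxymethyl)-2H-pyran-2-one
Product: 5 6-(chloromethyl)-3-hydroxy-2H-pyran-2-one
Conditions: SOCl2, 0 °C → rt
Reagents that add atoms: thionyl chloride, O=S(Cl)Cl
Why: Thionyl chloride converts the activated primary alcohol into the chloride via its chlorosulfite (alcohol-to-chloride substitution) and leaves the enolic hydroxyl alone, as is usual for hydroxymethyl-hydroxypyranones.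

Step 4
Reactants: 5 6-(chloromethyl)-3-hydroxy-2H-pyran-2-one
Product: 6 3-hydroxy-6-methyl-2H-pyran-2-one
Conditions: Zn dust, conc. HCl, H2O, 65 °C
Reagents that add atoms: none
Why: Zinc in acid reduces the doubly vinylogous α-chloro ester to the methyl group (dissolving-metal dehalogenation), the reaction that turns chloromethyl-hydroxypyranones into their methyl analogues.

Step 5
Reactants: 6 3-hydroxy-6-methyl-2H-pyran-2-one; 7 methyl (E)-3-(pinacolboryl)acrylate
Product: 8 exo-ester endo-boryl bridged lactone
Conditions: 9-O-(9-phenanthryl)cupreine or 9-O-(9-phenanthryl)cupreidine (10 mol %; the pseudoenantiomer that furnishes 8), Et2O, 0 °C → rt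
Reagents that add atoms: none
Why: The quinuclidine nitrogen deprotonates the 3-hydroxyl to an ion-paired oxido-pyrone dienolate while the catalyst 6'-OH hydrogen-bonds the acrylate carbonyl; the dienolate γ-carbon (pyrone C6, future C12) adds to the boron-bearing β-carbon and the ester α-carbon bonds to pyrone C3 (future C15), either in an asynchronous concerted [4+2] or as a Michael addition followed by a 6-exo-trig aldol closure of the ester enolate onto the C3 carbonyl. The closest known reaction type is the cinchona-amine-catalysed Diels–Alder reaction of 3-hydroxy-2-pyrones with acrylate-type dienophiles, and conjugate attack at the boron-bearing carbon of 3-borylacrylates is itself established. The one ring closed is the carbocycle C10–C11–C12–C13=C14–C15, which arrives with the O–C(=O) bridge already spanning C12 and C15, i.e. as the 2-oxabicyclo[2.2.2]octene. C12 and C15 are set together by the dienolate face that the chiral ion pair leaves open, C11 by the endo placement of boron (ester exo, the mode expected from the hydrogen-bonding 6'-OH catalyst type), and C10 by the E-geometry of the alkene, trans to C11 being also the thermodynamic arrangement of this epimerisable centre. The step needs regioselectivity, which the polarity match between the nucleophilic C6 terminus and the acrylate β-carbon secures, and exo-ester and enantioface selectivity, which rest on the catalyst binding the 3-oxide and the ester carbonyl of the substrates; it is run cold so that the adduct neither reverts nor loses CO2.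

Step 6
Reactants: 8 exo-ester endo-boryl bridged lactone
Product: 10 boryl tetronate, via ester ylide 9 (not isolated)
Conditions: Ph3P=C=C=O (1.3 equiv), PhCO2H (5 mol %), THF, 60 °C
Reagents that add atoms: (triphenylphosphoranylidene)ketene, O=C=C=P(c1ccccc1)(c1ccccc1)c1ccccc1
Why: The tertiary C15 hydroxyl, the only free hydroxyl because boron still masks the C11 oxygen, adds across the cumulated ylide, and the ester ylide 9 then olefinates the adjacent strained lactone carbonyl in a five-membered intramolecular Wittig reaction (the domino addition–Wittig tetronate synthesis from α-hydroxy esters), which keeps the C12–O–C16 bond, makes C16 the β-carbon of the butenolide and should be preferred over the six-membered closure onto the less electrophilic C9 methyl ester.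

Step 7
Reactants: 10 boryl tetronate
Product: 11 C11 alcohol
Conditions: NaBO3·4H2O, THF–H2O (1:1), rt
Reagents that add atoms: sodium perborate, [Na+].[Na+].O[B-]1(O)OO[B-](O)(O)OO1
Why: Perborate oxidises the C–B bond by 1,2-migration of C11 from boron to oxygen with retention (boronate oxidation), so the C11 hydroxyl appears on the side of the C13=C14 bridge under conditions mild enough for the vinylogous carbonate and the ester.

Step 8
Reactants: 11 C11 alcohol
Product: 14 C11 C13 syn-diol, via dimethylsilyl ether 12 (not isolated), via cyclic siloxane 13 (not isolated)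
Conditions: (HMe2Si)2NH, 60 °C, then evaporation; Pt2(dvds)3 (1 mol %), toluene, 60 °C; then 30% H2O2, KF, KHCO3, THF–MeOH, rt
Reagents that add atoms: hydrogen peroxide, OO
Why: The homoallylic C11–O–SiMe2H group can reach only C13 on the near face of the alkene, so platinum-catalysed 5-exo intramolecular hydrosilylation followed by Tamao oxidation (C–Si to C–O with retention) should put oxygen regiospecifically on C13 and hydrogen on C14, the C13 configuration (syn to C11–OH) being erased in the next step.

Step 9
Reactants: 14 C11 C13 syn-diol
Product: 15 C13 ketone C11 alcohol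
Conditions: TEMPO (0.3 equiv), PhI(OAc)2 (1.1 equiv), CH2Cl2, rt
Reagents that add atoms: none
Why: The bulky oxoammonium species of the TEMPO-mediated oxidation should discriminate between the two secondary carbinols, because the C11 carbinol C–H is eclipsed by the ester-bearing C10 substituent and deactivated as a β-hydroxy ester whereas the C13 carbinol has a methylene neighbour, so C13–OH is oxidised first.

Step 10
Reactants: 15 C13 ketone C11 alcohol
Product: 16 C13 ketone C11 TBS ether
Conditions: TBSOTf, 2,6-lutidine, CH2Cl2, −78 → 0 °C
Reagents that add atoms: tert-butyldimethylsilyl trifluoromethanesulfonate, CC(C)(C)[Si](C)(C)OS(=O)(=O)C(F)(F)F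
Why: Silyl triflate–lutidine silylation of the hindered secondary alcohol at low temperature outpaces enol silylation of the ketone and removes the risk of retro-aldol opening in the next step.

Step 11
Reactants: 16 C13 ketone C11 TBS ether
Product: 17 C13 methyl carbinol
Conditions: MeLi, anhydrous CeCl3, THF, −78 °C
Reagents that add atoms: methyllithium, [Li]C
Why: The weakly basic organocerium reagent adds to the hindered enolisable ketone in preference to the methyl ester and the vinylogous carbonate (organocerium 1,2-addition) and approaches C13 from the face beside the unsubstituted O–C16 bridge because the C11 silyl ether covers the other face, which places the methyl group syn to the ether bridge and the new hydroxyl syn to C11–O as in the target.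

Step 12
Reactants: 17 C13 methyl carbinol
Product: 18 C9 aldehyde
Conditions: DIBAL-H (2.2 equiv), CH2Cl2, −78 °C; Rochelle salt
Reagents that add atoms: none
Why: DIBAL-H at −78 °C reduces the methyl ester to the aldehyde through its aluminium hemiacetal (partial ester reduction) while the tetronate carbonyl is deactivated as a vinylogous carbonate, and the epimerisable C10 already holds its substituent trans to the C11 silyl ether, the more stable arrangement.

Step 13
Reactants: 18 C9 aldehyde
Product: 19 C10-vinyl tetronate core
Conditions: Ph3PCH3Br, KHMDS, THF, −78 → 0 °C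
Reagents that add atoms: methyltriphenylphosphonium bromide, C[P+](c1ccccc1)(c1ccccc1)c1ccccc1.[Br-]
Why: Wittig methylenation of the hindered aldehyde with the non-stabilised ylide gives the terminal vinyl group without touching the vinylogous carbonate, the tertiary hydroxyl being too weakly acidic to interfere.

Step 14
Reactants: 20 meso-2,4-dimethylglutaric anhydride
Product: 21 (2S,4R)-5-methoxy-2,4-dimethyl-5-oxopentanoic acid
Conditions: MeOH (10 equiv), (DHQ)2AQN or (DHQD)2AQN (10 mol %; whichever delivers the (2S,4R)-acid), Et2O, −40 °C
Reagents that add atoms: methanol, CO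
Why: The dimeric cinchona alkaloid acts as a chiral general base in the methanolysis of the meso anhydride (catalytic desymmetrisation of a cyclic anhydride), selecting one enantiotopic carbonyl and thereby fixing both methyl-bearing centres (future C4 and C6) at once.

Step 15
Reactants: 21 (2S,4R)-5-methoxy-2,4-dimethyl-5-oxopentanoic acid
Product: 23 (3R,5S)-3,5-dimethyloxan-2-one, via hydroxy ester 22 (not isolated)
Conditions: BH3·SMe2, THF, 0 °C → rt; then TsOH (cat.), toluene, rt
Reagents that add atoms: none
Why: Borane reduces the free acid and not the methyl ester (chemoselective acid reduction), and the δ-hydroxy ester lactonises under acid catalysis without touching either stereocentre.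

Step 16
Reactants: 23 (3R,5S)-3,5-dimethyloxan-2-one
Product: 24 (2R,4S)-5-hydroxy-N-methoxy-N,2,4-trimethylpentanamide
Conditions: MeNH(OMe)·HCl, i-PrMgCl, THF, −20 → 0 °C
Reagents that add atoms: N,O-dimethylhydroxylamine hydrochloride, CNOC.Cl
Why: The magnesium amide of N,O-dimethylhydroxylamine opens the lactone at low temperature (Weinreb aminolysis of an ester), giving the amide that becomes C7 and freeing the primary alcohol that becomes C3 under conditions known to spare an α-stereocentre.

Step 17
Reactants: 24 (2R,4S)-5-hydroxy-N-methoxy-N,2,4-trimethylpentanamide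
Product: 25 (2R,4S)-N-methoxy-N,2,4-trimethyl-5-oxopentanamide
Conditions: Dess–Martin periodinane, NaHCO3, CH2Cl2, 0 °C
Reagents that add atoms: none
Why: Buffered Dess–Martin oxidation converts the primary alcohol into the aldehyde under non-basic conditions that should leave the α-methyl stereocentre intact.

Step 18
Reactants: 19 C10-vinyl tetronate core; 25 (2R,4S)-N-methoxy-N,2,4-trimethyl-5-oxopentanamide
Product: 27 C3 carbinol Weinreb amide, via C2-lithio tetronate 26 (not isolated)
Conditions: LDA (2.2 equiv), THF, −78 °C; then 25, −78 °C; aq. NH4Cl at −78 °C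
Reagents that add atoms: none
Why: LDA forms the C13 alkoxide and then removes the vinylic C2 proton of the 5,5-disubstituted tetronate (α-lithiation of a 4-alkoxybutenolide), and the vinyl anion adds to the aldehyde far faster than to the Weinreb amide (1,2-addition), forming C2–C3 with a carbinol centre whose two epimers converge at the oxidation in step 21.

Step 19
Reactants: 27 C3 carbinol Weinreb amide
Product: 28 vinyl ketone
Conditions: CH2=CHMgBr (5 equiv), THF, −78 → 0 °C; inverse quench into cold 1 M HCl
Reagents that add atoms: vinylmagnesium bromide, C=C[Mg]Br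
Why: Excess vinyl Grignard reagent deprotonates the two hydroxyls and converts the Weinreb amide into the vinyl ketone through the chelated tetrahedral intermediate (Weinreb ketone synthesis), forming C7–C8, while the 3-alkylated tetronate is too electron-rich and hindered to compete and the acidic inverse quench keeps the liberated amine from adding to the enone.

Step 20
Reactants: 28 vinyl ketone
Product: 29 macrocyclic enone C3 carbinol
Conditions: Grubbs second-generation catalyst (10 mol %), CH2Cl2 (1 mM), 40 °C
Reagents that add atoms: none
Why: Ring-closing metathesis between the C10 vinyl group and the vinyl ketone under high dilution forms C8=C9 and the 11-membered carbocycle (RCM to a macrocyclic enone) with loss of ethene, the E-alkene being expected and its geometry being of no consequence since it is reduced in step 22.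

Step 21
Reactants: 29 macrocyclic enone C3 carbinol
Product: 30 macrocyclic enone acyl tetronate
Conditions: Dess–Martin periodinane, NaHCO3, CH2Cl2, rt
Reagents that add atoms: none
Why: Dess–Martin oxidation of the secondary C3 carbinol gives the 3-acyl tetronate, which turns C16 into a strongly electrophilic Michael position, the tertiary hydroxyl and the silyl ether being inert.

Step 22
Reactants: 30 macrocyclic enone acyl tetronate
Product: 32 C11 TBS ether of the target, via C8 enolate 31 (not isolated)
Conditions: L-Selectride (2.2 equiv), THF, −78 °C; aq. NH4Cl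
Reagents that add atoms: none
Why: The bulky borohydride delivers hydride to C9 of the strained enone (conjugate reduction) and the regiodefined C8 enolate attacks C16 of the acyl tetronate across the ring (transannular Michael addition, 5-exo-trig), closing cyclopentane and cyclooctane together, with C16 and C8 forced into the cis-fused configuration of the target because C8 can reach only the tetronate face turned toward C10, and with the stable β-keto lactone enolate as product.

Step 23
Reactants: 32 C11 TBS ether of the target
Product: 33 CNP0073203.1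
Conditions: HF·pyridine, THF–pyridine, 0 °C → rt
Reagents that add atoms: none
Why: Fluoride cleaves the hindered secondary silyl ether under mildly acidic conditions (HF·pyridine desilylation) that should leave the β-keto lactone enol, the β-alkoxy ketone and the tertiary alcohols untouched.

**Compound list**

1 | galactaric acid (mucic acid) | OC(=O)[C@H](O)[C@@H](O)[C@@H](O)[C@H](O)C(O)=O | starting material
2 | 3-acetoxy-2-oxo-2H-pyran-6-carboxylic acid | CC(=O)OC1=CC=C(C(=O)O)OC1=O | intermediate
3 | 3-hydroxy-2-oxo-2H-pyran-6-carboxylic acid | OC1=CC=C(C(=O)O)OC1=O | intermediate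
4 | 3-hydroxy-6-(hydroxymethyl)-2H-pyran-2-one | OCC1=CC=C(O)C(=O)O1 | intermediate
5 | 6-(chloromethyl)-3-hydroxy-2H-pyran-2-one | ClCC1=CC=C(O)C(=O)O1 | intermediate
6 | 3-hydroxy-6-methyl-2H-pyran-2-one | CC1=CC=C(O)C(=O)O1 | intermediate
7 | methyl (E)-3-(4,4,5,5-tetramethyl-1,3,2-dioxaborolan-2-yl)acrylate | COC(=O)/C=C/B1OC(C)(C)C(C)(C)O1 | starting material
8 | methyl 4-hydroxy-1-methyl-3-oxo-7-(pinacolboryl)-2-oxabicyclo[2.2.2]oct-5-ene-8-carboxylate; boryl group (C11) on the side of the C=C bridge, ester (C10) on the side of the lactone bridge | O[C@@]1(C(=O)O2)C=C[C@@]2(C)[C@@H](B3OC(C)(C)C(C)(C)O3)[C@@H]1C(=O)OC | intermediate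
9 | 8 with the C15 hydroxyl esterified as the (triphenylphosphoranylidene)acetate | O=C(C=P(c5ccccc5)(c6ccccc6)c7ccccc7)O[C@@]1(C(=O)O2)C=C[C@@]2(C)[C@@H](B3OC(C)(C)C(C)(C)O3)[C@@H]1C(=O)OC | intermediate
10 | boryl tetronate: 2-oxabicyclo[2.2.2]oct-5-ene (bridgeheads C12, C15) whose C16 is the β-carbon of the butenolide C15–O–C1(=O)–C2H=C16 and carries the ring oxygen from C12; C12–Me; C11–Bpin syn to C13=C14; C10–CO2Me anti to it | O4[C@@]1(C(=CC4=O)O2)C=C[C@@]2(C)[C@@H](B3OC(C)(C)C(C)(C)O3)[C@@H]1C(=O)OC | intermediate
11 | as 10 with C11–OH (syn to the C13=C14 bridge) in place of boron | O4[C@@]1(C(=CC4=O)O2)C=C[C@@]2(C)[C@@H](O)[C@@H]1C(=O)OC | intermediate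
12 | C11 O-dimethylsilyl (Si–H) ether of 11 | O4[C@@]1(C(=CC4=O)O2)C=C[C@@]2(C)[C@@H](O[SiH](C)C)[C@@H]1C(=O)OC | intermediate
13 | cyclic siloxane: C11–O–SiMe2–C13 five-membered ring on the saturated C13–C14 bridge | O4[C@@]1(C(=CC4=O)O2)C[C@@H]5[C@@]2(C)[C@@H](O[Si]5(C)C)[C@@H]1C(=O)OC | intermediate
14 | C11,C13 syn-diol (both hydroxyls in the sector between the C11–C10 and C13–C14 bridges); tetronate and C9 methyl ester as before | O4[C@@]1(C(=CC4=O)O2)C[C@@H](O)[C@@]2(C)[C@@H](O)[C@@H]1C(=O)OC | intermediate
15 | C13 ketone with free C11–OH | O4[C@@]1(C(=CC4=O)O2)CC(=O)[C@@]2(C)[C@@H](O)[C@@H]1C(=O)OC | intermediate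
16 | C13 ketone, C11–OTBS | O4[C@@]1(C(=CC4=O)O2)CC(=O)[C@@]2(C)[C@@H](O[Si](C)(C)C(C)(C)C)[C@@H]1C(=O)OC | intermediate
17 | C13 tertiary carbinol: C13–Me syn to the ether bridge, C13–OH syn to C11–OTBS; C9 methyl ester | O4[C@@]1(C(=CC4=O)O2)C[C@@](C)(O)[C@@]2(C)[C@@H](O[Si](C)(C)C(C)(C)C)[C@@H]1C(=O)OC | intermediate
18 | as 17 with C9 as the aldehyde | O4[C@@]1(C(=CC4=O)O2)C[C@@](C)(O)[C@@]2(C)[C@@H](O[Si](C)(C)C(C)(C)C)[C@@H]1C=O | intermediate
19 | as 17 with a vinyl group on C10 (C9=CH2) | O4[C@@]1(C(=CC4=O)O2)C[C@@](C)(O)[C@@]2(C)[C@@H](O[Si](C)(C)C(C)(C)C)[C@@H]1C=C | intermediate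
20 | meso-(cis)-2,4-dimethylglutaric anhydride | C[C@@H]1C[C@H](C)C(=O)OC1=O | starting material
21 | (2S,4R)-5-methoxy-2,4-dimethyl-5-oxopentanoic acid | C[C@@H](C(=O)OC)C[C@H](C)C(=O)O | intermediate
22 | methyl (2R,4S)-5-hydroxy-2,4-dimethylpentanoate | C[C@@H](C(=O)OC)C[C@H](C)CO | intermediate
23 | (3R,5S)-3,5-dimethyloxan-2-one | C[C@@H]1C[C@H](C)COC1=O | intermediate
24 | (2R,4S)-5-hydroxy-N-methoxy-N,2,4-trimethylpentanamide | C[C@@H](C(=O)N(C)OC)C[C@H](C)CO | intermediate
25 | (2R,4S)-N-methoxy-N,2,4-trimethyl-5-oxopentanamide | C[C@@H](C(=O)N(C)OC)C[C@H](C)C=O | intermediate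
26 | 19 as its C13 lithium alkoxide, lithiated at C2 | O4[C@@]1(C(=C([Li])C4=O)O2)C[C@@](C)(O[Li])[C@@]2(C)[C@@H](O[Si](C)(C)C(C)(C)C)[C@@H]1C=C | intermediate
27 | 19 bearing at C2 the chain C3H(OH)–C4H(Me)–C5H2–C6H(Me)–C7(=O)N(OMe)Me (4S,6R; C3 epimers) | O4[C@@]1(C(=C(C4=O)C(O)[C@@H](C)C[C@@H](C)C(=O)N(C)OC)O2)C[C@@](C)(O)[C@@]2(C)[C@@H](O[Si](C)(C)C(C)(C)C)[C@@H]1C=C | intermediate
28 | as 27 with C7 as the vinyl ketone (C3 epimers) | O4[C@@]1(C(=C(C4=O)C(O)[C@@H](C)C[C@@H](C)C(=O)C=C)O2)C[C@@](C)(O)[C@@]2(C)[C@@H](O[Si](C)(C)C(C)(C)C)[C@@H]1C=C | intermediate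
29 | 11-membered carbocycle C2–C3–C4–C5–C6–C7–C8=C9–C10–C15–C16 with (E)-C8=C9 enone and C3 carbinol (C3 epimers) | O4[C@@]1(C(=C(C4=O)C(O)[C@@H](C)C[C@@H](C)C(=O)/C=C/5)O2)C[C@@](C)(O)[C@@]2(C)[C@@H](O[Si](C)(C)C(C)(C)C)[C@@H]15 | intermediate
30 | as 29 with C3 ketone (3-acyl tetronate) | O4[C@@]1(C(=C(C4=O)C(=O)[C@@H](C)C[C@@H](C)C(=O)/C=C/5)O2)C[C@@](C)(O)[C@@]2(C)[C@@H](O[Si](C)(C)C(C)(C)C)[C@@H]15 | intermediate
31 | C7–C8 enolate of the 8,9-dihydro macrocycle (drawn as lithium enolate) | O4[C@@]1(C(=C(C4=O)C(=O)[C@@H](C)C[C@@H](C)C(O[Li])=CC5)O2)C[C@@](C)(O)[C@@]2(C)[C@@H](O[Si](C)(C)C(C)(C)C)[C@@H]15 | intermediate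
32 | target skeleton with C11–OTBS | C[C@@H]1C[C@H](C)/C(O)=C2/C(=O)O[C@]34C[C@@](C)(O)[C@]5(C)O[C@]23[C@@H](C[C@H]4[C@@H]5O[Si](C)(C)C(C)(C)C)C1=O | intermediate
33 | CNP0073203.1: β-keto-γ-lactone enol; cyclopentane C8–C9–C10–C15–C16 and cyclooctane C2–C3–C4–C5–C6–C7–C8–C16 cis-fused on the 2-oxabicyclo[2.2.2]octane; (4S,6R) | C[C@@H]1C[C@H](C)/C(O)=C2/C(=O)O[C@]34C[C@@](C)(O)[C@]5(C)O[C@]23[C@@H](C[C@H]4[C@@H]5O)C1=O | target

**Step count**

Total: 23 steps. Longest linear sequence: 19 steps (steps 1–13, then 18–23); the side-chain branch is steps 14–17.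

**Steps most likely to fail**

Step 5. The cycloaddition may proceed with poor exo/endo control, the ester rather than the boryl group taking the endo position, which would invert both C10 and C11 relative to the bridgeheads, or with low enantioface selectivity for this new dienophile. The fallback sets out from 6 and uses methyl (Z)-3-(pinacolboryl)acrylate F1, obtained from methyl (Z)-3-iodoacrylate by Miyaura borylation, under the endo-selective variant of the same amine-catalysed cycloaddition (9-thiourea cinchona catalyst). With the cis dienophile the endo mode places boron over the alkene bridge as required and gives the all-endo cis adduct F2, the C10 epimer of 8. Equilibration of the epimerisable C10 with a catalytic amidine base then moves the ester to the trans position and returns to 8.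

Step 6. Addition of the hindered tertiary hydroxyl to the cumulated ylide may be slow enough that thermal loss of CO2 from the bridged lactone, or Wittig closure onto the C9 ester, overtakes tetronate formation. The fallback sets out from 8 and forms the same ring by Claisen chemistry. Acetylation (Ac2O, DMAP) gives the C15 acetate F3. LiHMDS at −78 °C then triggers a Lacey–Dieckmann cyclisation in which the acetate enolate attacks C16 and expels the C12 alkoxide, giving the ring-opened tetronic acid F4 with a free tertiary allylic C12 hydroxyl. Acid-catalysed intramolecular O-alkylation of the tetronic acid by that carbinol (CSA, benzene, water removal) recloses the oxabicycle and returns to 10.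

Step 9. Site discrimination between the two secondary carbinols may be insufficient, leading to oxidation at C11 or to the diketone. The fallback sets out from 11 and protects before the alkene is touched. Silylation (TBSOTf, 2,6-lutidine) gives the C11 TBS ether F5. Epoxidation with mCPBA on the alkene face remote from the silyl ether gives the epoxide F6. Opening with phenylselenide (PhSeSePh, NaBH4, EtOH) should occur at C14, because the silyl ether blocks the backside of C13, and gives the hydroxy selenide F7. Radical deselenation (Bu3SnH, AIBN) gives the C13 alcohol F8, and Dess–Martin oxidation returns to 16.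

**Further compounds**

F1 | step 5 | methyl (Z)-3-(4,4,5,5-tetramethyl-1,3,2-dioxaborolan-2-yl)acrylate | COC(=O)/C=C\B1OC(C)(C)C(C)(C)O1
F2 | step 5 | C10 epimer of 8 (ester and boryl group both on the side of the C=C bridge) | O[C@@]1(C(=O)O2)C=C[C@@]2(C)[C@@H](B3OC(C)(C)C(C)(C)O3)[C@H]1C(=O)OC
F3 | step 6 | C15 O-acetate of 8 | CC(=O)O[C@@]1(C(=O)O2)C=C[C@@]2(C)[C@@H](B3OC(C)(C)C(C)(C)O3)[C@@H]1C(=O)OC
F4 | step 6 | ring-opened tetronic acid: spiro butenolide at C15 with C16–OH, free C12 tertiary allylic alcohol, C11–Bpin, C10–CO2Me | O4[C@@]1(C(O)=CC4=O)C=C[C@](C)(O)[C@@H](B3OC(C)(C)C(C)(C)O3)[C@@H]1C(=O)OC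
F5 | step 9 | C11 TBS ether of 11 | O4[C@@]1(C(=CC4=O)O2)C=C[C@@]2(C)[C@@H](O[Si](C)(C)C(C)(C)C)[C@@H]1C(=O)OC
F6 | step 9 | C13,C14 epoxide of F5 on the face of the ether bridge | O4[C@@]1(C(=CC4=O)O2)[C@@H]5O[C@@H]5[C@@]2(C)[C@@H](O[Si](C)(C)C(C)(C)C)[C@@H]1C(=O)OC
F7 | step 9 | C14 phenylselanyl C13 alcohol (trans) | O4[C@@]1(C(=CC4=O)O2)[C@@H]([Se]c6ccccc6)[C@H](O)[C@@]2(C)[C@@H](O[Si](C)(C)C(C)(C)C)[C@@H]1C(=O)OC
F8 | step 9 | C13 secondary alcohol (hydroxyl on the face of the ether bridge), C11–OTBS | O4[C@@]1(C(=CC4=O)O2)C[C@H](O)[C@@]2(C)[C@@H](O[Si](C)(C)C(C)(C)C)[C@@H]1C(=O)OC
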